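A small charge of Ja in the cold, the noon run, ends with Jf at 27 %, ahead of Jg at 12 %. The larger, warmer spring run ends the other way round, with Jg at 34 % and Jf at 9 %. Jd exchanges into the complex Ja, giving Je and then Jf, and Jg appears late.

common to all: Jd 93 mM (held)
- noon: Ja 0.54 M; temperature 15 °C; run made earlier
- spring: Ja 1.2 M; temperature 28 °C; run made earlier
- gamma: Ja 0.80 M; temperature 20 °C; time 25 min
- delta: Ja 0.80 M; temperature 28 °C; time 25 min
- eta: Ja 0.80 M; temperature 36 °C; time 25 min

| run | time / min | Ja / % | Jg / % | Jf / % | Je / % |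
|---|---|---|---|---|---|
| noon | 6.00 | 81 | 2 | 4 | 14 |
| noon | 12.0 | 69 | 3 | 12 | 15 |
| noon | 20.0 | 57 | 6 | 23 | 17 |
| noon | 25.0 | 52 | 7 | 27 | 18 |
| noon | 30.0 | 42 | 12 | 27 | 14 |
| spring | 6.00 | 82 | 2 | 5 | 13 |
| spring | 12.0 | 70 | 2 | 12 | 15 |
| spring | 20.0 | 56 | 17 | 13 | 15 |
| spring | 25.0 | 53 | 25 | 12 | 11 |
| spring | 30.0 | 46 | 34 | 9 | 12 |

(scatter of a reading: 1.5 percentage points)

1. which of these there is most of at the end, counted by the Ja in it, gamma (Ja / Jf / Je / Jg)
2. which of these there is most of at the end, counted by the Ja in it, delta (Ja / Jf / Je / Jg)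
3. which of these there is most of at the end, counted by the Ja in it, eta (Ja / Jf / Je / Jg)
4. final amount of the leader among these, as a percentage of the Ja charged, in gamma
5. final amount of the leader among these, as a percentage of the Ja charged, in delta
6. final amount of the leader among these, as a percentage of the Ja charged, in eta

Two times can be read from these runs. The feed time τf is the time in which Ja falls by a factor e, reckoned as first order from the last reading of each run and averaged: 36.6 min. The drain time τd is the inverse of κ, which is the rise of Jg per minute over the last readings divided by the mean Jf there. It reads 42.8 min in noon and 6.67 min in spring. Their ratio N = τf/τd is thus 0.855 in noon, where Jf stays ahead, and 5.49 in spring, where Jg does.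

The reckoning here takes κ as a pseudo-first-order constant proportional to the charge, and it puts the remaining change between the two runs down to temperature, geometrically. Then τd is 19.2 min in gamma, 10.0 min in delta and 5.21 min in eta. For delta, 3.66 is N, the feed time over the drain time; gamma has 1.91 and eta 7.02. So Jf should stay ahead of Jg in gamma, and Jg ahead of Jf in delta and eta. Ja, by τf, stands near 50.5 % in each flask, though noon and spring mix charge and temperature, which leaves its lead in eta open.

The forecast gave Ja at 51 %, Ja at 51 % and Ja at 50 %, reading Jg's onset as “a concentration threshold”.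

Gamma ends with Ja at 49.2 %, delta with Ja at 40.0 %, and eta with Jg at 44.8 %.

    Jd ⇌ Jb, rate k1*(csat - [Jb]) (kL = 0.790 /min)
    Jc + Jf → Jg (k = 0.100 /M/min, Ea = 51.0 kJ/mol)
    Je + Jb ⇌ Jc + Jf (K = 30.0, k = 2.50 /M/min, Ea = 54.0 kJ/mol, ΔH = −5.00 kJ/mol)
    Ja + Jb ⇌ Jc + Je (K = 4.80, k = 0.780 /M/min, Ea = 50.0 kJ/mol, ΔH = 14.0 kJ/mol)
    (constants at 20 °C)

At N = 3.66, delta holds Jg at 28.7 % and Jf at 18.5 %. A neighbour of delta charged with 0.20 M of Ja keeps Ja at 14.2 % after 25.0 min, which gives that flask its own τf of 12.8 min. Its τd, scaled from delta by the leaving ligand Jc that each flask holds at that time, 0.627 M against 0.264 M, is 23.8 min, so N = 0.538 in the neighbour, which holds Jf at 46.0 % and Jg at 31.0 %.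

All runs are simulated with constants of no real substance; scatter was added.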